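Ring A is opened at C3–C4 (labdane numbering). The gem-dimethyl quaternary carbon C4 beside the C5 ring-fusion methine is read as the isopropenyl group of (S)-carvone, whose ring becomes ring B (C=O at C9, methyl on C8). In the key step an iron hydride transfers a hydrogen atom to the isopropenyl CH2, and the tertiary C4 radical closes ring A by 6-endo addition to the CH2 terminus (C3) of a vinyl sulfone carried by quaternary C10. This joins two alkene carbons and creates C4 with both methyl groups and the trans-decalin in one operation. The precursor is a 6,6-dialkylated carvone; the sulfone is then excised, and side chain and glyceride are attached by Negishi coupling and esterification.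

Key step: step 5

Remark: the target is read as the ent-labd-8-en-15-oate (5R,10R,13R) of 1-O-acetyl-sn-glycerol, acylated at O2 (glycerol C2 = S). Ring A = C1–C5, C10 and ring B = C5–C10. The half-ester 12 is assumed to be purchasable (otherwise it comes from enzymatic desymmetrisation of dimethyl 3-methylglutarate).

Step 1
Reactants: 1 phenyl vinyl sulfone
Product: 2 2-(phenylsulfonyl)prop-2-en-1-ol
Conditions: 37% aq. HCHO, DABCO, THF, rt
Reagents that add atoms: formaldehyde, C=O
Why: Morita–Baylis–Hillman reaction, in which DABCO adds to the vinyl sulfone, the α-sulfonyl carbanion adds to formaldehyde and loss of DABCO restores the alkene; no stereocentre is formed.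

Step 2
Reactants: 2 2-(phenylsulfonyl)prop-2-en-1-ol
Product: 3 3-bromo-2-(phenylsulfonyl)prop-1-ene
Conditions: PBr3, Et2O, 0 °C
Reagents that add atoms: phosphorus tribromide, BrP(Br)Br
Why: Bromination of a primary allylic alcohol with PBr3 (SN2 on the phosphite; an SN2′ path would give the same constitution because the 2-sulfonylallyl unit is symmetric).

Step 3
Reactants: 4 (S)-(+)-carvone
Product: 6 (5S,6R)-2,6-dimethyl-5-(prop-1-en-2-yl)cyclohex-2-en-1-one (trans-6-methylcarvone), via carvone lithium α′-enolate 5 (not isolated)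
Conditions: LiN(i-Pr)2 (LDA), THF, −78 °C; MeI, −78 to 0 °C
Reagents that add atoms: iodomethane, CI
Why: Kinetic α′-deprotonation gives the cross-conjugated enolate and enolate alkylation with MeI should occur mainly anti to the neighbouring isopropenyl group; the C6 configuration is erased in step 4, so any cis epimer is carried along.

Step 4
Reactants: 6 (5S,6R)-6-methylcarvone; 3 3-bromo-2-(phenylsulfonyl)prop-1-ene
Product: 8 (5R,6R)-2,6-dimethyl-6-[2-(phenylsulfonyl)prop-2-en-1-yl]-5-(prop-1-en-2-yl)cyclohex-2-en-1-one, via 6-methylcarvone lithium enolate 7 (not isolated)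
Conditions: LiN(i-Pr)2 (LDA), THF, −78 °C; then 3, −78 to −30 °C
Reagents that add atoms: none
Why: Enolate alkylation by addition–elimination (SN2′) on the bromomethyl vinyl sulfone, in which the electrophile should enter anti to the adjacent isopropenyl group, setting the quaternary centre (future C10) with the sulfonylallyl arm trans and the methyl cis to the isopropenyl group, as is usual for the second alkylation of 6-alkylcarvones.

Step 5
Reactants: 8 (5R,6R)-2,6-dimethyl-6-[2-(phenylsulfonyl)prop-2-en-1-yl]-5-(prop-1-en-2-yl)cyclohex-2-en-1-one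
Product: 9 (4aR,8aR)-2,5,5,8a-tetramethyl-7-(phenylsulfonyl)-4a,5,6,7,8,8a-hexahydronaphthalen-1(4H)-one (epimer mixture at C7, which is labdane C2)
Conditions: Fe(acac)3, PhSiH3, EtOH/ethylene glycol (5:1), 0.02 M, 60 °C
Reagents that add atoms: none
Why: An iron hydride (trivalent iron) formed from Fe(acac)3 and PhSiH3 in ethanol transfers a hydrogen atom to the CH2 of the isopropenyl group (Markovnikov), the tertiary C4 radical adds to the unsubstituted terminus (C3) of the vinyl sulfone, and the α-sulfonyl C2 radical is reduced by divalent iron and protonated by ethanol. The closest known reaction type is the iron-mediated reductive olefin coupling (hydrogen-atom-transfer Giese addition of an unactivated alkene to an electron-poor alkene), used here intramolecularly. Ring A closes in a 6-endo-trig mode, which should beat 5-exo because the nucleophilic tertiary radical attacks the β-carbon of the acceptor while the α-carbon is fully substituted. C4 is not stereogenic, the trans ring fusion follows from the trans arrangement of the two arms on C5 and C10 set in step 4 (both equatorial on ring B), and C2 forms as an epimer mixture that disappears in step 6. The step needs chemoselective hydrogen-atom transfer to the electron-rich 1,1-disubstituted alkene in the presence of the vinyl sulfone and the ring B enone, which the polarity of the metal hydride secures; attack of the C4 radical on the enone would close a four-membered ring and is excluded, and dilution suppresses intermolecular coupling.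

Step 6
Reactants: 9 (4aR,8aR)-2,5,5,8a-tetramethyl-7-(phenylsulfonyl)-4a,5,6,7,8,8a-hexahydronaphthalen-1(4H)-one
Product: 11 (4aR,8aR)-2,5,5,8a-tetramethyl-3,4,4a,5,6,7,8,8a-octahydronaphthalen-1-yl trifluoromethanesulfonate, via decalone lithium enolate 10 (not isolated)
Conditions: Li, NH3/THF, t-BuOH (2 equiv), −78 °C; isoprene; evaporate NH3; PhNTf2, THF, 0 °C to rt
Reagents that add atoms: N-phenylbis(trifluoromethanesulfonimide), O=S(=O)(N(c1ccccc1)S(=O)(=O)C(F)(F)F)C(F)(F)F
Why: Dissolving-metal reduction does two known things in one flask, the Birch-type conjugate reduction of the enone to its lithium enolate (the only enolate possible, since C10 is quaternary) and the reductive cleavage of the secondary C–SO2Ph bond, and O-triflation of the enolate then fixes the tetrasubstituted C8=C9 double bond without touching C5 or C10.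

Step 7
Reactants: 12 (R)-3-methylglutaric acid monomethyl ester
Product: 13 methyl (3R)-5-hydroxy-3-methylpentanoate
Conditions: BH3·SMe2, THF, 0 °C to rt
Reagents that add atoms: none
Why: Chemoselective borane reduction of the free carboxylic acid in the presence of the methyl ester (acyloxyborane pathway), with the stereocentre not involved and the hydroxy ester used at once to avoid lactonisation.

Step 8
Reactants: 13 methyl (3R)-5-hydroxy-3-methylpentanoate
Product: 14 methyl (3S)-5-iodo-3-methylpentanoate
Conditions: I2, PPh3, imidazole, CH2Cl2, 0 °C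
Reagents that add atoms: iodine, II
Why: Appel-type iodination of the primary alcohol by SN2 at CH2; the stereocentre is remote and only its descriptor changes.

Step 9
Reactants: 14 methyl (3S)-5-iodo-3-methylpentanoate; 11 (4aR,8aR)-2,5,5,8a-tetramethyl-3,4,4a,5,6,7,8,8a-octahydronaphthalen-1-yl trifluoromethanesulfonate
Product: 16 methyl (3R)-3-methyl-5-[(4aR,8aR)-2,5,5,8a-tetramethyl-3,4,4a,5,6,7,8,8a-octahydronaphthalen-1-yl]pentanoate, via alkylzinc iodide 15 (not isolated)
Conditions: Zn, LiCl, THF, 40 °C; then 11, PdCl2(dppf), THF/NMP, 60 °C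
Reagents that add atoms: none
Why: Zinc insertion into the primary iodide tolerates the ester, and Negishi coupling of the alkylzinc iodide with the alkenyl triflate forms C9–C11 with the double bond fixed at C8=C9, the bisphosphine ligand favouring reductive elimination over β-hydride elimination and C13 remaining untouched.

Step 10
Reactants: 16 methyl (3R)-3-methyl-5-[(4aR,8aR)-2,5,5,8a-tetramethyl-3,4,4a,5,6,7,8,8a-octahydronaphthalen-1-yl]pentanoate
Product: 17 (3R)-3-methyl-5-[(4aR,8aR)-2,5,5,8a-tetramethyl-3,4,4a,5,6,7,8,8a-octahydronaphthalen-1-yl]pentanoic acid (ent-labd-8-en-15-oic acid)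
Conditions: LiOH, THF/MeOH/H2O, 40 °C; aq. HCl work-up
Reagents that add atoms: lithium hydroxide, [Li+].[OH-]
Why: Saponification by acyl–oxygen cleavage; C13 is β to the carbonyl and cannot epimerise, and the tetrasubstituted alkene is inert to base.

Step 11
Reactants: 18 (S)-solketal [(4S)-2,2-dimethyl-1,3-dioxolane-4-methanol]
Product: 19 (4S)-4-{[(4-methoxybenzyl)oxy]methyl}-2,2-dimethyl-1,3-dioxolane
Conditions: NaH, PMBCl, Bu4NI, THF/DMF, 0 °C to rt
Reagents that add atoms: 4-methoxybenzyl chloride, COc1ccc(CCl)cc1
Why: Williamson etherification of the primary alkoxide with iodide catalysis; acetonide and stereocentre are unaffected.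

Step 12
Reactants: 19 (4S)-4-{[(4-methoxybenzyl)oxy]methyl}-2,2-dimethyl-1,3-dioxolane
Product: 20 (2R)-3-[(4-methoxybenzyl)oxy]propane-1,2-diol
Conditions: AcOH/H2O (4:1), 40 °C
Reagents that add atoms: none
Why: Acid-catalysed acetal hydrolysis under conditions mild enough to keep the PMB ether; the stereocentre is not involved.

Step 13
Reactants: 20 (2R)-3-[(4-methoxybenzyl)oxy]propane-1,2-diol
Product: 21 (2S)-2-hydroxy-3-[(4-methoxybenzyl)oxy]propyl acetate
Conditions: AcCl, 2,4,6-collidine, CH2Cl2, −78 °C
Reagents that add atoms: acetyl chloride, CC(Cl)=O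
Why: Kinetically controlled monoacylation of the primary hydroxyl of a 1,2-diol at low temperature with a hindered pyridine base, leaving the secondary hydroxyl free.

Step 14
Reactants: 17 ent-labd-8-en-15-oic acid; 21 (2S)-2-hydroxy-3-[(4-methoxybenzyl)oxy]propyl acetate
Product: 22 (2S)-1-acetoxy-3-[(4-methoxybenzyl)oxy]propan-2-yl (3R)-3-methyl-5-[(4aR,8aR)-2,5,5,8a-tetramethyl-3,4,4a,5,6,7,8,8a-octahydronaphthalen-1-yl]pentanoate
Conditions: EDC·HCl, DMAP, CH2Cl2, 0 °C to rt
Reagents that add atoms: none
Why: Steglich-type esterification (carbodiimide/DMAP) of the secondary alcohol at low temperature, expected to outrun acetyl migration, with all stereocentres retained because no bond to them is broken.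

Step 15
Reactants: 22 (2S)-1-acetoxy-3-[(4-methoxybenzyl)oxy]propan-2-yl ent-labd-8-en-15-oate
Product: 23 (2S)-1-acetoxy-3-hydroxypropan-2-yl (3R)-3-methyl-5-[(4aR,8aR)-2,5,5,8a-tetramethyl-3,4,4a,5,6,7,8,8a-octahydronaphthalen-1-yl]pentanoate (target)
Conditions: DDQ, CH2Cl2/pH 7 phosphate buffer, 0 °C
Reagents that add atoms: none
Why: Oxidative PMB ether cleavage by DDQ (hydride abstraction, then hydrolysis of the hemiacetal) under neutral buffered conditions, chosen because neither acid nor base is present to drive acyl migration to the free primary hydroxyl, and the tetrasubstituted alkene should not be oxidised at 0 °C.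

Compound list
1 | phenyl vinyl sulfone | C=CS(=O)(=O)c1ccccc1 | starting material
2 | 2-(phenylsulfonyl)prop-2-en-1-ol | C=C(CO)S(=O)(=O)c1ccccc1 | intermediate
3 | 3-bromo-2-(phenylsulfonyl)prop-1-ene | C=C(CBr)S(=O)(=O)c1ccccc1 | intermediate
4 | (S)-(+)-carvone, (5S)-2-methyl-5-(prop-1-en-2-yl)cyclohex-2-en-1-one | CC1=CC[C@@H](CC1=O)C(C)=C | starting material
5 | lithium (3S)-6-methyl-3-(prop-1-en-2-yl)cyclohexa-1,5-dien-1-olate (kinetic α′-enolate of carvone) | [Li]OC1=C[C@@H](C(C)=C)CC=C1C | intermediate
6 | (5S,6R)-2,6-dimethyl-5-(prop-1-en-2-yl)cyclohex-2-en-1-one (trans-6-methylcarvone) | O=C1C(C)=CC[C@H](C(C)=C)[C@H]1C | intermediate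
7 | lithium (3R)-2,6-dimethyl-3-(prop-1-en-2-yl)cyclohexa-1,5-dien-1-olate (α′-enolate of 6) | [Li]OC1=C(C)[C@@H](C(C)=C)CC=C1C | intermediate
8 | (5R,6R)-2,6-dimethyl-6-[2-(phenylsulfonyl)prop-2-en-1-yl]-5-(prop-1-en-2-yl)cyclohex-2-en-1-one | O=C1C(C)=CC[C@H](C(C)=C)[C@@]1(C)CC(=C)S(=O)(=O)c1ccccc1 | intermediate
9 | (4aR,8aR)-2,5,5,8a-tetramethyl-7-(phenylsulfonyl)-4a,5,6,7,8,8a-hexahydronaphthalen-1(4H)-one (C7 epimers) | O=C1C(C)=CC[C@@H]2C(C)(C)CC(S(=O)(=O)c3ccccc3)C[C@@]12C | intermediate
10 | lithium (4aR,8aR)-2,5,5,8a-tetramethyl-3,4,4a,5,6,7,8,8a-octahydronaphthalen-1-olate | [Li]OC1=C(C)CC[C@@H]2C(C)(C)CCC[C@@]12C | intermediate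
11 | (4aR,8aR)-2,5,5,8a-tetramethyl-3,4,4a,5,6,7,8,8a-octahydronaphthalen-1-yl trifluoromethanesulfonate | O=S(=O)(OC1=C(C)CC[C@@H]2C(C)(C)CCC[C@@]12C)C(F)(F)F | intermediate
12 | (R)-3-methylglutaric acid monomethyl ester, (3R)-5-methoxy-3-methyl-5-oxopentanoic acid | COC(=O)C[C@H](C)CC(=O)O | starting material
13 | methyl (3R)-5-hydroxy-3-methylpentanoate | COC(=O)C[C@H](C)CCO | intermediate
14 | methyl (3S)-5-iodo-3-methylpentanoate | COC(=O)C[C@H](C)CCI | intermediate
15 | [(3S)-5-methoxy-3-methyl-5-oxopentyl]zinc iodide | COC(=O)C[C@H](C)CC[Zn]I | intermediate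
16 | methyl (3R)-3-methyl-5-[(4aR,8aR)-2,5,5,8a-tetramethyl-3,4,4a,5,6,7,8,8a-octahydronaphthalen-1-yl]pentanoate | COC(=O)C[C@H](C)CCC1=C(C)CC[C@@H]2C(C)(C)CCC[C@@]12C | intermediate
17 | (3R)-3-methyl-5-[(4aR,8aR)-2,5,5,8a-tetramethyl-3,4,4a,5,6,7,8,8a-octahydronaphthalen-1-yl]pentanoic acid | OC(=O)C[C@H](C)CCC1=C(C)CC[C@@H]2C(C)(C)CCC[C@@]12C | intermediate
18 | (S)-solketal, (4S)-2,2-dimethyl-1,3-dioxolane-4-methanol | CC1(C)OC[C@H](CO)O1 | starting material
19 | (4S)-4-{[(4-methoxybenzyl)oxy]methyl}-2,2-dimethyl-1,3-dioxolane | CC1(C)OC[C@H](COCc2ccc(OC)cc2)O1 | intermediate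
20 | (2R)-3-[(4-methoxybenzyl)oxy]propane-1,2-diol | OC[C@H](COCc1ccc(OC)cc1)O | intermediate
21 | (2S)-2-hydroxy-3-[(4-methoxybenzyl)oxy]propyl acetate | CC(=O)OC[C@H](COCc1ccc(OC)cc1)O | intermediate
22 | (2S)-1-acetoxy-3-[(4-methoxybenzyl)oxy]propan-2-yl (3R)-3-methyl-5-[(4aR,8aR)-2,5,5,8a-tetramethyl-3,4,4a,5,6,7,8,8a-octahydronaphthalen-1-yl]pentanoate | CC(=O)OC[C@H](COCc1ccc(OC)cc1)OC(=O)C[C@H](C)CCC1=C(C)CC[C@@H]2C(C)(C)CCC[C@@]12C | intermediate
23 | (2S)-1-acetoxy-3-hydroxypropan-2-yl (3R)-3-methyl-5-[(4aR,8aR)-2,5,5,8a-tetramethyl-3,4,4a,5,6,7,8,8a-octahydronaphthalen-1-yl]pentanoate | CC(=O)OC[C@H](CO)OC(=O)C[C@H](C)CCC1=C(C)CC[C@@H]2C(C)(C)CCC[C@@]12C | target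

Total step count: 15.
Longest linear sequence: 9 steps from phenyl vinyl sulfone (steps 1, 2, 4, 5, 6, 9, 10, 14, 15).

Steps most likely to fail

1. Step 5. The tertiary C4 radical may be reduced before it cyclises (net hydrogenation of the isopropenyl group), or hydrogen may be delivered to the vinyl sulfone first. Fallback: the same radical would be made from a halide under tin hydride chain conditions, which lack a metal hydride that can intercept it. Setting out from 8, Markovnikov hydrobromination of the isopropenyl group (HBr, CH2Cl2, −40 °C, as in the classical hydrobromination of carvone) should give (5S,6R)-5-(2-bromopropan-2-yl)-2,6-dimethyl-6-[2-(phenylsulfonyl)prop-2-en-1-yl]cyclohex-2-en-1-one F1. Slow addition of Bu3SnH with AIBN in benzene at 80 °C would then effect the 6-endo radical cyclisation and return to the route at 9.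

2. Step 6. C–S cleavage may stay incomplete (deprotonation next to sulfur protects the sulfone from electron transfer), aryl–sulfur cleavage may compete, or the lithium salts may consume the triflating agent so that O-triflation of the hindered enolate stalls. Fallback: the sulfone is kept until after the coupling. Setting out from 9, conjugate reduction with LiBH(s-Bu)3 in THF at −78 °C and trapping with PhNTf2 should give (4aR,8aR)-2,5,5,8a-tetramethyl-7-(phenylsulfonyl)-3,4,4a,5,6,7,8,8a-octahydronaphthalen-1-yl trifluoromethanesulfonate F2. Negishi coupling of F2 with 15 under the conditions of step 9 would give methyl (3R)-3-methyl-5-[(4aR,8aR)-2,5,5,8a-tetramethyl-7-(phenylsulfonyl)-3,4,4a,5,6,7,8,8a-octahydronaphthalen-1-yl]pentanoate F3. Reductive desulfonylation of F3 with Mg in MeOH at 50 °C comes back to the route at 16.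

3. Step 9. Oxidative addition of palladium into the tetrasubstituted triflate next to quaternary C10 may be slow, so that protodezincation or β-hydride elimination takes over. Fallback: a nickel-catalysed reductive cross-electrophile coupling, which needs no preformed organometal and engages the alkyl iodide as a radical. Setting out from 11 and 14 (NiBr2(dme), 4,4′-di-tert-butyl-2,2′-bipyridine, Mn, DMA, rt), it returns to the route at 16 and makes no compound outside the list (none F0).

Further compounds
F1 | step 5 | (5S,6R)-5-(2-bromopropan-2-yl)-2,6-dimethyl-6-[2-(phenylsulfonyl)prop-2-en-1-yl]cyclohex-2-en-1-one | O=C1C(C)=CC[C@H](C(C)(C)Br)[C@@]1(C)CC(=C)S(=O)(=O)c1ccccc1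
F2 | step 6 | (4aR,8aR)-2,5,5,8a-tetramethyl-7-(phenylsulfonyl)-3,4,4a,5,6,7,8,8a-octahydronaphthalen-1-yl trifluoromethanesulfonate | O=S(=O)(OC1=C(C)CC[C@@H]2C(C)(C)CC(S(=O)(=O)c3ccccc3)C[C@@]12C)C(F)(F)F
F3 | step 6 | methyl (3R)-3-methyl-5-[(4aR,8aR)-2,5,5,8a-tetramethyl-7-(phenylsulfonyl)-3,4,4a,5,6,7,8,8a-octahydronaphthalen-1-yl]pentanoate | COC(=O)C[C@H](C)CCC1=C(C)CC[C@@H]2C(C)(C)CC(S(=O)(=O)c3ccccc3)C[C@@]12C
F0 | step 9 | none | none
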